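## Structural features

The target is a 14-membered carbocycle (C1–C14) carrying two five-membered lactones. An α-methylene-γ-butyrolactone is fused across C1–C14 (ring oxygen on C1; C15 with its exocyclic CH2 and the carbonyl C16 on C14). An α-substituted butenolide spans C5–C7 (ring oxygen on C5, C6=C7 inside the macrocycle, carbonyl on C7). The macrocycle also holds an (E)-trisubstituted C2=C3 alkene with the C3 methyl, a 1,1-disubstituted methylene on C11, and a secondary allylic hydroperoxide at C10. C1 (S) and C14 (R) are adjacent and trans on the lactone, whereas C5 (R) and C10 (R) are separated from them and from each other by sp2 carbons, so no centre can be relied on to control another. Fragile groups are the hydroperoxide (reduction, acid- or base-induced fragmentation), the α-methylene lactone (conjugate addition, migration of the double bond into the ring), the butenolide γ-hydrogen at C5 (epimerisation through the furanolate) and the allylic acyloxy bond at C1. The real difficulties are closing a 14-membered ring that contains four alkenes, fixing three mutually remote stereo-elements by reagent control, and introducing C10–OOH last under conditions that are neither basic nor reducing. The key step exploits the array C5(O)–C6=C7(C=O)–C8–C9–C10(O): a butenolide whose α-carbon C7 carries a chain oxygenated two carbons beyond C8 is the signature of a ruthenium ene-type coupling between a 4-hydroxy-2-ynoate (C5–C7) and an O-silylated allylic alcohol (C8–C10), which closes the carbocycle and the butenolide together.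

## Logic of the disconnections

30 ⇒ 28. The C10–OOH bond is cut. A hydroperoxide cannot be carried through metal catalysis or hydride reduction, so it is placed last and traced to the C10 epimeric carbinol. The forward step must be a clean invertive substitution at an allylic carbon (through 29) without base.

28 ⇒ 27 ⇒ 26. The C10–H bond is cut (carbinol to ketone), then the ketone is traced to its C9=C10 silyl enol ether. This turns an isolated stereocentre into a prochiral enone that a chiral reagent can address without help from the ring. The demand is a reduction that ignores two lactones and a hydrolysis that avoids nucleophiles able to add to the enone.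

26 ⇒ 24. The C7–C8 bond and the butenolide O–C(=O) bond are cut. Both rings open in one retrosynthetic operation to an acyclic hydroxy-ynoate with a terminal vinyl group, and the C10 centre of 24 need not be defined because it is flattened. The forward step must form the bond at the ynoate α-carbon, engage only the monosubstituted alkene, and outrun oligomerisation.

24 ⇒ 21 + 22. The C5–C6 bond is cut next to the carbinol. This sets C5 by a catalytic asymmetric alkynylation and delays the electrophilic ynoate until just before ring closure. The demand is that a β,γ-unsaturated aldehyde survive mildly basic zinc conditions.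

21 ⇒ 20 ⇒ 19. No skeletal bond is cut; the C5 oxidation level is adjusted and a primary silyl ether is removed in the presence of the secondary bis-allylic one. This lets the same silyl group serve on both oxygens.

19 ⇒ 13 + 17. The C1–C14 bond and the lactone O–C16 bond are cut. The methylene lactone with both adjacent stereocentres comes from an enal and a 2-alkoxycarbonyl allylboronate in one operation. The forward step requires the γ-substituent of 13 to be trans to the CH2B group (for the trans lactone) and a chiral acid to choose the aldehyde face.

13 ⇒ 11 ⇒ 9. The C15–CH2B bond and then the C15–C16 bond are cut. The stereodefined allylboronate derives from an ynoate by conjugate hydrometallation and trapping, and the ynoate from a terminal alkyne. The hydrometallation must be syn and the trapping must retain geometry.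

9 ⇒ 8 ⇒ 7 ⇒ 4 + 5, and 4 ⇒ 1 + 2. The C10–C11 bond is cut (alkenyl anion plus enal), then the C12–C13 bond (propargyl anion plus allylic bromide). All of C8–C15 comes from three small commercial pieces; C10 may be racemic. The alkyne needs a silyl cap during the halogen–lithium exchange.

17 ⇒ 16 ⇒ 14. The C3–CH3 and C1–C2 bonds are cut across the alkyne of 14. One carbometallation sets the (E)-trisubstituted alkene with complete regio- and stereocontrol and delivers C1 at the alcohol level.

## Other disconnections considered

Alternative 1: The cut is the bond between the lactone α-carbon and C14, with the exocyclic methylene added afterwards. In the forward sense the macrocyclic C1 diazophosphonoacetate A1 (C14 still a CH2, C10=C11 as the trisubstituted alkene) would be treated with Rh2(O2CC3F7)4 to give the α-phosphono lactone A2 by 1,5 C–H insertion. Olefination with formaldehyde would then give ovatodiolide A6, and a singlet-oxygen ene reaction would have to install C10–OOH and the C11 methylene.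
- In its favour: the Michael-acceptor lactone appears only at the end, and C14 is set by relay from C1 without an external chiral catalyst. On both points it is better than the chosen plan, which carries the methylene lactone through eight steps and needs a chiral acid for C1/C14.
- Against it: the carbenoid sits on an allylic ester, so cyclopropanation of C2=C3 (and of C10=C11) competes directly with insertion into an unactivated methylene C–H. The macrocycle and butenolide must be built beforehand by another ring closure. The C10 oxygen is not used as a handle, so a photooxygenation without reagent control over site or face is needed.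
- Comparison: structurally the chosen plan makes the C10 oxygen part of the ring-closing retron, whereas this one ignores it. Mechanistically the chosen plan relies on selectivities inherent to the catalyst, this one on chemoselectivity of a free carbenoid next to an alkene. In step economy it forms one ring per key step against two, and adds olefination and photooxygenation.

Alternative 2: The cut is C10–C11. The iodoalkene aldehyde A3 would be closed with CrCl2, catalytic NiCl2 and a chiral oxazoline–sulfonamide ligand to give the (10S)-carbinol A4, which is identical with 28 of the chosen route.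
- In its favour: ring closure and the C10 carbinol arise together at the correct oxidation level, so enol-ether hydrolysis and ketone reduction are unnecessary. After the key step it is two steps shorter, which is better than the chosen plan. Organochromium reagents tolerate lactones and enoates, which is equal to the tolerance required of ruthenium.
- Against it: facial selectivity at C10 must be imposed by the ligand during a macrocyclisation, where ring conformation may be mismatched. The aldehyde is α-unbranched and enolisable. Chromium is needed in large amount at high dilution. The butenolide is no longer formed by the ring closure and needs its own steps earlier.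
- Comparison: the chosen plan builds two rings catalytically and sets C10 afterwards in an unconstrained, reagent-controlled reduction, which is more predictable. The endgame (sulfonate, then H2O2) and its risk are the same in both.

Alternative 3: The cut is C6=C7. The 15-membered macrolactone A5, with a vinyl group on C5 and a methylene on C7, would undergo transannular ring-closing metathesis with the second-generation Grubbs catalyst to give ovatodiolide A6 and ethylene. The butenolide and the carbocycle form together, and photooxygenation must then give the target.
- In its favour: two rings close in one step, which is equal to the chosen plan. Macrolactonisation to A5 is reliable, no protecting groups are needed, and C5 comes from a simple chiral allylic alcohol. If the final ene reaction were selective the route would be shorter, which would be better than the chosen plan.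
- Against it: the two reacting alkenes must meet across the ring. A5 contains a second acrylate-type methylene that can also enter metathesis, and closing a trisubstituted electron-poor alkene needs forcing conditions that favour oligomers. The ene reaction on A6 must choose C10=C11 over C2=C3, abstract hydrogen from the methyl and not from C9 or C12, and set C10 from ring conformation alone.
- Comparison: the chosen plan fixes the position and configuration of the C10 oxygen by reagent-controlled steps, at the cost of three steps after ring closure.

Key step: step 13

Remarks on the chemistry: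
- Locants C1–C14 are the ring carbons of the carbocycle (C1 lactone O–CH, C5 butenolide O–CH, C10 peroxide carbon, C14 lactone β-CH); C15 and C16 are the α-carbon and carbonyl of the methylene lactone.
- C10 is carried as both epimers from 7 to 24 and is left undefined in the SMILES. It arises from an unselective addition and becomes sp2 in step 13, so defining it would add steps without benefit. C1, C5 and C14 of 24 and 26 have the target configuration.
- 14 is taken as purchasable; otherwise it is one silylation from 3-butyn-1-ol.
- The choice of (S,S)-ProPhenol in step 12 is an assignment from recalled models and needs checking on a model aldehyde; the requirement is Si-face delivery at C5. The facial sense of the auxiliary in the step 9 fallback is not asserted and needs the same check.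

## Route

Step 1
Reactants: 1 1-(trimethylsilyl)propyne; 2 2,3-dibromopropene
Product: 4 (5-bromohex-5-en-1-yn-1-yl)trimethylsilane, via propargyllithium 3 (not isolated)
Conditions: n-BuLi, TMEDA, Et2O, −78 to 0 °C; then 2, −78 °C to rt
Reagents that add atoms: none
Why: Propargylic lithiation of the silyl-capped alkyne followed by alkylation of an allylic bromide; direct and allylic-shift substitution give the same product, the vinylic bromide is inert, and the silyl group keeps the anion reacting at the propargylic carbon.

Step 2
Reactants: 4 (5-bromohex-5-en-1-yn-1-yl)trimethylsilane; 5 acrolein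
Product: 7 4-methylidene-8-(trimethylsilyl)oct-1-en-7-yn-3-ol (racemic), via alkenyllithium 6 (not isolated)
Conditions: t-BuLi (2 equiv), Et2O, −78 °C; then 5, −78 °C; aq. NH4Cl
Reagents that add atoms: none
Why: Bromine–lithium exchange and 1,2-addition of the hard alkenyllithium to the enal carbonyl at low temperature; the carbinol (future C10) may be racemic because this centre is flattened in step 13.

Step 3
Reactants: 7 4-methylidene-8-(trimethylsilyl)oct-1-en-7-yn-3-ol
Product: 8 tert-butyldimethyl{[4-methylidene-8-(trimethylsilyl)oct-1-en-7-yn-3-yl]oxy}silane (racemic)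
Conditions: TBSCl, imidazole, DMF, rt
Reagents that add atoms: tert-butyldimethylsilyl chloride, CC(C)(C)[Si](C)(C)Cl
Why: Standard O-silylation of a secondary alcohol; the silyl ether is the group that later becomes the enol silane in the ene-type coupling.

Step 4
Reactants: 8 tert-butyldimethyl{[4-methylidene-8-(trimethylsilyl)oct-1-en-7-yn-3-yl]oxy}silane
Product: 9 tert-butyldimethyl[(4-methylideneoct-1-en-7-yn-3-yl)oxy]silane (racemic)
Conditions: K2CO3, MeOH, rt
Reagents that add atoms: none
Why: Methanolysis of the alkynyl C–Si bond (protodesilylation); the hindered O–Si bond is stable to carbonate in methanol.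

Step 5
Reactants: 9 tert-butyldimethyl[(4-methylideneoct-1-en-7-yn-3-yl)oxy]silane
Product: 11 methyl 7-[(tert-butyldimethylsilyl)oxy]-6-methylidenenon-8-en-2-ynoate (racemic), via lithium acetylide 10 (not isolated)
Conditions: n-BuLi, THF, −78 °C; then ClCO2Me, −78 to 0 °C
Reagents that add atoms: methyl chloroformate, COC(=O)Cl
Why: Acetylide formation and C-acylation with a chloroformate; one equivalent of base at −78 °C removes only the alkyne hydrogen, not the bis-allylic one.

Step 6
Reactants: 11 methyl 7-[(tert-butyldimethylsilyl)oxy]-6-methylidenenon-8-en-2-ynoate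
Product: 13 methyl (2Z)-7-[(tert-butyldimethylsilyl)oxy]-6-methylidene-2-[(4,4,5,5-tetramethyl-1,3,2-dioxaborolan-2-yl)methyl]nona-2,8-dienoate (racemic at the silyloxy carbon), via vinylalane 12 (not isolated)
Conditions: i-Bu2AlH, HMPA, THF, 0 °C; then ICH2Bpin, 0 °C to rt
Reagents that add atoms: 2-(iodomethyl)-4,4,5,5-tetramethyl-1,3,2-dioxaborolane, CC1(C)OB(CI)OC1(C)C
Why: Conjugate syn-hydroalumination of the ynoate puts H on the β-carbon cis to aluminium, and C-alkylation of the α-aluminio enoate by the iodomethylboronate keeps that geometry; the alkyl chain therefore ends cis to the ester and trans to CH2B, which is the geometry needed for anti addition in step 9.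

Step 7
Reactants: 14 tert-butyl(but-3-yn-1-yloxy)dimethylsilane
Product: 16 (2E)-5-[(tert-butyldimethylsilyl)oxy]-3-methylpent-2-en-1-ol, via alkenylalane 15 (not isolated)
Conditions: AlMe3, Cp2ZrCl2 (20 mol %), CH2Cl2, 0 °C to rt; then (CH2O)n, rt; aq. potassium sodium tartrate
Reagents that add atoms: trimethylaluminium, C[Al](C)C; paraformaldehyde (as formaldehyde), C=O
Why: Negishi carboalumination adds methyl and aluminium syn across the alkyne with methyl on the internal carbon, and hydroxymethylation of the alkenylalane proceeds with retention, fixing the (E)-C2=C3 alkene and the C3 methyl.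

Step 8
Reactants: 16 (2E)-5-[(tert-butyldimethylsilyl)oxy]-3-methylpent-2-en-1-ol
Product: 17 (2E)-5-[(tert-butyldimethylsilyl)oxy]-3-methylpent-2-enal
Conditions: MnO2, CH2Cl2, rt
Reagents that add atoms: none
Why: Selective heterogeneous oxidation of an allylic alcohol to the enal without E/Z erosion or over-oxidation.

Step 9
Reactants: 13 methyl (2Z)-7-[(tert-butyldimethylsilyl)oxy]-6-methylidene-2-[(pinacolatoboryl)methyl]nona-2,8-dienoate; 17 (2E)-5-[(tert-butyldimethylsilyl)oxy]-3-methylpent-2-enal
Product: 19 (4R,5S)-5-[(1E)-4-(tert-butyldimethylsilyloxy)-2-methylbut-1-en-1-yl]-4-[4-(tert-butyldimethylsilyloxy)-3-methylidenehex-5-en-1-yl]-3-methylideneoxolan-2-one (both epimers at the silyloxy carbon of the hexenyl chain), via anti-hydroxy ester 18 (not isolated)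
Conditions: (R)-TRIP (10 mol %), 4 Å MS, toluene, 0 °C to rt; then p-TsOH·H2O (cat.), rt
Reagents that add atoms: none
Why: Chiral-phosphoric-acid-catalysed allylboration through a closed chair (Zimmerman–Traxler) transition state: the γ-substituent trans to CH2B sits pseudo-equatorial and gives the anti adduct, hence the trans lactone, while the (R)-acid directs the allyl unit to the Re face of the enal, giving 1S and with it 14R. Acid then completes lactonisation by acyl substitution, which touches neither centre.

Step 10
Reactants: 19 (4R,5S)-bis-silyl lactone
Product: 20 (4R,5S)-4-[4-(tert-butyldimethylsilyloxy)-3-methylidenehex-5-en-1-yl]-5-[(1E)-4-hydroxy-2-methylbut-1-en-1-yl]-3-methylideneoxolan-2-one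
Conditions: HF·pyridine, pyridine, THF, 0 °C
Reagents that add atoms: none
Why: Buffered fluoride cleaves the unhindered primary silyl ether much faster than the secondary bis-allylic one, and the medium is neither basic nor nucleophilic towards the methylene lactone.

Step 11
Reactants: 20 (4R,5S)-primary alcohol
Product: 21 (3E)-4-{(2S,3R)-3-[4-(tert-butyldimethylsilyloxy)-3-methylidenehex-5-en-1-yl]-4-methylidene-5-oxooxolan-2-yl}-3-methylbut-3-enal
Conditions: Dess–Martin periodinane, NaHCO3, CH2Cl2, 0 °C; used crude
Reagents that add atoms: none
Why: Dess–Martin oxidation is neutral and fast, the usual way to make a β,γ-unsaturated aldehyde without migration of the alkene into conjugation.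

Step 12
Reactants: 21 (3E)-β,γ-unsaturated aldehyde; 22 ethyl propiolate
Product: 24 ethyl (4R,6E)-7-{(2S,3R)-3-[4-(tert-butyldimethylsilyloxy)-3-methylidenehex-5-en-1-yl]-4-methylidene-5-oxooxolan-2-yl}-4-hydroxy-6-methylhept-6-en-2-ynoate (both C10 epimers), via alkynylzinc 23 (not isolated)
Conditions: (S,S)-ProPhenol (20 mol %), Me2Zn, Ph3PO (40 mol %), toluene, 0 to 4 °C
Reagents that add atoms: none
Why: Catalytic asymmetric alkynylation: Me2Zn zincates the propiolate and the dinuclear zinc–ProPhenol complex delivers the alkynyl group to the Si face of the aldehyde, giving 5R. The methylene lactone does not react with alkylzinc in the absence of copper or oxygen.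

Step 13
Reactants: 24 hydroxy-ynoate (both C10 epimers)
Product: 26 (1S,5R,14R)-macrocyclic bis-lactone bearing the (2E)-alkene, the C11 methylene and the (9Z)-C9=C10 tert-butyldimethylsilyl enol ether, via macrocyclic hydroxy enoate 25 (not isolated)
Conditions: [CpRu(MeCN)3]PF6 (10 mol %), acetone, 0.002 M, slow addition of 24, rt to 50 °C
Reagents that add atoms: none
Why: After loss of acetonitrile the cationic CpRu fragment binds the C6≡C7 ynoate and the C8=C9 vinyl group and cyclises oxidatively to a ruthenacyclopentene in which C7 is bonded to C8; syn β-hydride elimination of the only available hydrogen (C10–H) and reductive elimination at C6 release the (6Z)-enoate 25 with a C9=C10 silyl enol ether. The closest known reaction type is the ruthenium-catalysed alkene–alkyne (Alder-ene) coupling of terminal alkenes with 4-hydroxy-2-alkynoates to give butenolides, including macrocyclising cases, and its use with allyl silyl ethers as enol silane precursors. The 14-membered carbocycle closes in an endo mode with respect to both π-systems (all four reacting carbons end up in the ring), and the butenolide closes by 5-exo-trig acyl substitution of the C5 hydroxyl on the cis ester with loss of ethanol. No stereocentre is created: C1, C5 and C14 are spectators and C10 becomes sp2, so both C10 epimers converge, and the enol ether geometry, set by the syn-coplanar Ru–C9–C10–H arrangement, is of no consequence after hydrolysis. The step needs bond formation at the ynoate α-carbon, which is inherent to free 4-hydroxy-2-ynoates with this catalyst, and reaction of the monosubstituted alkene only, which is secured because the 1,1-disubstituted (C11 and lactone methylenes) and trisubstituted (C2=C3) alkenes do not enter the ruthenacycle. Ring closure must outrun oligomerisation; this is addressed by slow addition at high dilution and helped by the rigid (E)-alkene and trans lactone in the tether.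

Step 14
Reactants: 26 macrocyclic silyl enol ether
Product: 27 (1S,5R,14R)-10-oxo macrocyclic bis-lactone (C10 ketone conjugated with the C11 methylene)
Conditions: Bu4NF, AcOH, THF, −20 °C
Reagents that add atoms: none
Why: Fluoride cleaves the O–Si bond and the resulting enolate is protonated at C9, giving the enone; the acetic acid buffer prevents epimerisation at C5, and no nucleophile that adds to the vinyl ketone is present.

Step 15
Reactants: 27 C10 enone
Product: 28 (1S,5R,10S,14R)-10-hydroxy macrocyclic bis-lactone
Conditions: (R)-2-methyl-CBS-oxazaborolidine (1 equiv), catecholborane, toluene, −78 °C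
Reagents that add atoms: none
Why: Corey–Bakshi–Shibata reduction: the ketone binds the boron anti to its larger substituent (the α-branched alkenyl C11) and hydride is delivered to the face that gives 10S under reagent control. Lactones, butenolide and isolated alkenes are inert to catecholborane at this temperature.

Step 16
Reactants: 28 (10S)-alcohol
Product: 30 4-methylene-5β-hydroperoxyovatodiolide (1S,5R,10R,14R), via allylic mesylate 29 (not isolated)
Conditions: MsCl, Et3N, CH2Cl2, −40 °C; then anhydrous H2O2 in Et2O (excess), −78 to −20 °C
Reagents that add atoms: hydrogen peroxide, OO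
Why: Sulfonylation with retention, then bimolecular displacement by neutral hydrogen peroxide (an α-effect nucleophile) with inversion gives 10R. Without hydroperoxide anion the two conjugate acceptors are not epoxidised, and the cold, weakly ionising medium disfavours allyl cation formation.

## Compound list

1 | 1-(trimethylsilyl)propyne | CC#C[Si](C)(C)C | starting material
2 | 2,3-dibromopropene | C=C(Br)CBr | starting material
3 | [3-(trimethylsilyl)prop-2-yn-1-yl]lithium | [Li]CC#C[Si](C)(C)C | intermediate (not isolated)
4 | (5-bromohex-5-en-1-yn-1-yl)trimethylsilane | C=C(Br)CCC#C[Si](C)(C)C | intermediate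
5 | acrolein | C=CC=O | starting material
6 | [6-(trimethylsilyl)hex-1-en-5-yn-2-yl]lithium | [Li]C(=C)CCC#C[Si](C)(C)C | intermediate (not isolated)
7 | 4-methylidene-8-(trimethylsilyl)oct-1-en-7-yn-3-ol (racemic) | C=CC(O)C(=C)CCC#C[Si](C)(C)C | intermediate
8 | tert-butyldimethyl{[4-methylidene-8-(trimethylsilyl)oct-1-en-7-yn-3-yl]oxy}silane (racemic) | C=CC(O[Si](C)(C)C(C)(C)C)C(=C)CCC#C[Si](C)(C)C | intermediate
9 | tert-butyldimethyl[(4-methylideneoct-1-en-7-yn-3-yl)oxy]silane (racemic) | C=CC(O[Si](C)(C)C(C)(C)C)C(=C)CCC#C | intermediate
10 | lithium acetylide of 9 | [Li]C#CCCC(=C)C(O[Si](C)(C)C(C)(C)C)C=C | intermediate (not isolated)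
11 | methyl 7-[(tert-butyldimethylsilyl)oxy]-6-methylidenenon-8-en-2-ynoate (racemic) | COC(=O)C#CCCC(=C)C(O[Si](C)(C)C(C)(C)C)C=C | intermediate
12 | methyl (2E)-2-[bis(2-methylpropyl)alumanyl]-7-[(tert-butyldimethylsilyl)oxy]-6-methylidenenona-2,8-dienoate | COC(=O)/C([Al](CC(C)C)CC(C)C)=C\CCC(=C)C(O[Si](C)(C)C(C)(C)C)C=C | intermediate (not isolated)
13 | methyl (2Z)-7-[(tert-butyldimethylsilyl)oxy]-6-methylidene-2-[(4,4,5,5-tetramethyl-1,3,2-dioxaborolan-2-yl)methyl]nona-2,8-dienoate (racemic at C7) | COC(=O)/C(CB1OC(C)(C)C(C)(C)O1)=C\CCC(=C)C(O[Si](C)(C)C(C)(C)C)C=C | intermediate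
14 | tert-butyl(but-3-yn-1-yloxy)dimethylsilane | C#CCCO[Si](C)(C)C(C)(C)C | starting material
15 | [(1E)-4-(tert-butyldimethylsilyloxy)-2-methylbut-1-en-1-yl]dimethylalumane | C[Al](C)/C=C(\C)CCO[Si](C)(C)C(C)(C)C | intermediate (not isolated)
16 | (2E)-5-[(tert-butyldimethylsilyl)oxy]-3-methylpent-2-en-1-ol | OC/C=C(\C)CCO[Si](C)(C)C(C)(C)C | intermediate
17 | (2E)-5-[(tert-butyldimethylsilyl)oxy]-3-methylpent-2-enal | O=C/C=C(\C)CCO[Si](C)(C)C(C)(C)C | intermediate
18 | methyl (3R,4S,5E)-8-(tert-butyldimethylsilyloxy)-3-[4-(tert-butyldimethylsilyloxy)-3-methylidenehex-5-en-1-yl]-4-hydroxy-6-methyl-2-methylideneoct-5-enoate (both epimers at the hexenyl silyloxy carbon) | COC(=O)C(=C)[C@@H](CCC(=C)C(O[Si](C)(C)C(C)(C)C)C=C)[C@@H](O)/C=C(\C)CCO[Si](C)(C)C(C)(C)C | intermediate (not isolated)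
19 | (4R,5S)-5-[(1E)-4-(tert-butyldimethylsilyloxy)-2-methylbut-1-en-1-yl]-4-[4-(tert-butyldimethylsilyloxy)-3-methylidenehex-5-en-1-yl]-3-methylideneoxolan-2-one (both C10 epimers) | CC(C)(C)[Si](C)(C)OCC/C(C)=C/[C@@H]1OC(=O)C(=C)[C@H]1CCC(=C)C(O[Si](C)(C)C(C)(C)C)C=C | intermediate
20 | (4R,5S)-4-[4-(tert-butyldimethylsilyloxy)-3-methylidenehex-5-en-1-yl]-5-[(1E)-4-hydroxy-2-methylbut-1-en-1-yl]-3-methylideneoxolan-2-one (both C10 epimers) | OCC/C(C)=C/[C@@H]1OC(=O)C(=C)[C@H]1CCC(=C)C(O[Si](C)(C)C(C)(C)C)C=C | intermediate
21 | (3E)-4-{(2S,3R)-3-[4-(tert-butyldimethylsilyloxy)-3-methylidenehex-5-en-1-yl]-4-methylidene-5-oxooxolan-2-yl}-3-methylbut-3-enal (both C10 epimers) | O=CC/C(C)=C/[C@@H]1OC(=O)C(=C)[C@H]1CCC(=C)C(O[Si](C)(C)C(C)(C)C)C=C | intermediate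
22 | ethyl propiolate | C#CC(=O)OCC | starting material
23 | ethyl 3-(methylzincio)prop-2-ynoate | CCOC(=O)C#C[Zn]C | intermediate (not isolated)
24 | ethyl (4R,6E)-7-{(2S,3R)-3-[4-(tert-butyldimethylsilyloxy)-3-methylidenehex-5-en-1-yl]-4-methylidene-5-oxooxolan-2-yl}-4-hydroxy-6-methylhept-6-en-2-ynoate (1S,5R,14R; both C10 epimers) | CCOC(=O)C#C[C@H](O)C/C(C)=C/[C@@H]1OC(=O)C(=C)[C@H]1CCC(=C)C(O[Si](C)(C)C(C)(C)C)C=C | intermediate
25 | macrocyclic (6Z)-enoate: 14-membered ring with free C5 hydroxyl, ethyl ester on C7 and (9Z)-C9=C10 silyl enol ether (1S,5R,14R) | CCOC(=O)/C1=C\[C@H](O)C/C(C)=C/[C@@H]2OC(=O)C(=C)[C@H]2CCC(=C)/C(O[Si](C)(C)C(C)(C)C)=C/C1 | intermediate (not isolated)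
26 | (1S,5R,14R)-macrocyclic bis-lactone with (2E)-C2=C3, C11 methylene and (9Z)-C9=C10 tert-butyldimethylsilyl enol ether | C=C1C(=O)O[C@H]2/C=C(\C)C[C@@H]3C=C(C/C=C(\O[Si](C)(C)C(C)(C)C)C(=C)CC[C@H]12)C(=O)O3 | intermediate
27 | (1S,5R,14R)-10-oxo macrocyclic bis-lactone (C10 enone) | C=C1C(=O)O[C@H]2/C=C(\C)C[C@@H]3C=C(CCC(=O)C(=C)CC[C@H]12)C(=O)O3 | intermediate
28 | (1S,5R,10S,14R)-10-hydroxy macrocyclic bis-lactone | C=C1C(=O)O[C@H]2/C=C(\C)C[C@@H]3C=C(CC[C@H](O)C(=C)CC[C@H]12)C(=O)O3 | intermediate
29 | (1S,5R,10S,14R)-10-methanesulfonyloxy macrocyclic bis-lactone | C=C1C(=O)O[C@H]2/C=C(\C)C[C@@H]3C=C(CC[C@H](OS(C)(=O)=O)C(=C)CC[C@H]12)C(=O)O3 | intermediate (not isolated)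
30 | 4-methylene-5β-hydroperoxyovatodiolide (1S,5R,10R,14R) | C=C1C(=O)O[C@H]2/C=C(\C)C[C@@H]3C=C(CC[C@@H](OO)C(=C)CC[C@H]12)C(=O)O3 | target

## Step count and least certain steps

Total: 16 steps. Longest linear sequence: 14 steps (steps 1–6, then 9–16); the second branch contributes steps 7 and 8.

Step 13 (key step). Most likely to go wrong: intermolecular coupling competing with ring closure, and sequestration of the cationic ruthenium by the 1,4-diene of the substrate or by the 2-silyloxy-1,3-diene that accumulates as product. Slow turnover would also give ruthenium hydride time to move the lactone methylene into the ring. Fallback: set out from 24 and cleave the remaining silyl ether (HF·pyridine, THF, rt) to the C10 carbinol F1. Ring closure of F1 with [CpRu(MeCN)3]PF6 or CpRu(cod)Cl uses the allylic alcohol as the ene donor, so the product is a dienol that tautomerises at once and no silyloxydiene is formed. The route is rejoined at 27, with step 14 omitted.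

Step 9. Most likely to go wrong: slow catalysed addition, because the ester-substituted allylboronate is a weak nucleophile, so that an unselective background pathway and long reaction times erode facial selectivity. Fallback (auxiliary control in place of catalyst control): set out from 9, acylate its acetylide 10 with the chloroformate of 8-phenylmenthol (whichever enantiomer leads to the 1S,14R series) to give the 8-phenylmenthyl ynoate F2, and convert it as in step 6 into the auxiliary-bearing allylboronate F3. Addition of F3 to 17 with Sc(OTf)3 (cat.) at low temperature, then acid lactonisation with release of the auxiliary, returns to 19.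

Step 16. Most likely to go wrong: ionisation of the allylic sulfonate before substitution, which loses the C10 configuration and lets peroxide enter at the exocyclic terminus; acid liberated in the step could also fragment the allylic hydroperoxide. Fallback (an anionic, protected peroxide nucleophile in a dipolar solvent, to enforce the bimolecular pathway): set out from 28, form 29 as before, and treat it with 2-methoxyprop-2-yl hydroperoxide and Cs2CO3 or CsOH·H2O in DMF at 0 °C to give the (10R)-peroxyketal F4. Mild hydrolysis (AcOH, THF, H2O) comes back at 30. The base makes this riskier for the two conjugate acceptors than the neutral main procedure.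

Step 12. Most likely to go wrong: enolisation of the β,γ-unsaturated aldehyde under the basic zinc alkoxide conditions (migration of C2=C3 into conjugation, self-condensation) and weaker facial discrimination for an α-unbranched aldehyde. Fallback (addition, oxidation, asymmetric reduction): set out from 21 and add lithiated 22 (LiN(SiMe3)2, THF, −78 °C) to give the C5-epimeric hydroxy-ynoate F5. Oxidise F5 with Dess–Martin periodinane to the ynone F6, and reduce F6 with (R)-Alpine-Borane (Midland reduction, neat, rt), which gives the (R)-propargylic alcohol and returns to 24.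

## Further compounds

F1 | step 13 | ethyl (4R,6E)-4-hydroxy-7-{(2S,3R)-3-(4-hydroxy-3-methylidenehex-5-en-1-yl)-4-methylidene-5-oxooxolan-2-yl}-6-methylhept-6-en-2-ynoate (both C10 epimers) | CCOC(=O)C#C[C@H](O)C/C(C)=C/[C@@H]1OC(=O)C(=C)[C@H]1CCC(=C)C(O)C=C
F2 | step 9 | 8-phenylmenthyl 7-[(tert-butyldimethylsilyl)oxy]-6-methylidenenon-8-en-2-ynoate (auxiliary stereochemistry not shown here or in F3) | CC1CCC(C(C1)OC(=O)C#CCCC(=C)C(O[Si](C)(C)C(C)(C)C)C=C)C(C)(C)c1ccccc1
F3 | step 9 | 8-phenylmenthyl (2Z)-7-[(tert-butyldimethylsilyl)oxy]-6-methylidene-2-[(4,4,5,5-tetramethyl-1,3,2-dioxaborolan-2-yl)methyl]nona-2,8-dienoate | CC1CCC(C(C1)OC(=O)/C(CB2OC(C)(C)C(C)(C)O2)=C\CCC(=C)C(O[Si](C)(C)C(C)(C)C)C=C)C(C)(C)c1ccccc1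
F4 | step 16 | (1S,5R,10R,14R)-10-[(2-methoxypropan-2-yl)peroxy] macrocyclic bis-lactone | C=C1C(=O)O[C@H]2/C=C(\C)C[C@@H]3C=C(CC[C@@H](OOC(C)(C)OC)C(=C)CC[C@H]12)C(=O)O3
F5 | step 12 | ethyl (6E)-7-{(2S,3R)-3-[4-(tert-butyldimethylsilyloxy)-3-methylidenehex-5-en-1-yl]-4-methylidene-5-oxooxolan-2-yl}-4-hydroxy-6-methylhept-6-en-2-ynoate (both C5 epimers) | CCOC(=O)C#CC(O)C/C(C)=C/[C@@H]1OC(=O)C(=C)[C@H]1CCC(=C)C(O[Si](C)(C)C(C)(C)C)C=C
F6 | step 12 | ethyl (6E)-7-{(2S,3R)-3-[4-(tert-butyldimethylsilyloxy)-3-methylidenehex-5-en-1-yl]-4-methylidene-5-oxooxolan-2-yl}-6-methyl-4-oxohept-6-en-2-ynoate | CCOC(=O)C#CC(=O)C/C(C)=C/[C@@H]1OC(=O)C(=C)[C@H]1CCC(=C)C(O[Si](C)(C)C(C)(C)C)C=C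
A1 | alternative 1 | macrocyclic butenolide C1 diazo(diethoxyphosphoryl)acetate (C14 as CH2, (10E)-C10=C11) | CCOP(=O)(OCC)C(=[N+]=[N-])C(=O)O[C@H]1/C=C(\C)C[C@@H]2C=C(CC/C=C(\C)CCC1)C(=O)O2
A2 | alternative 1 | α-(diethoxyphosphoryl) trans-lactone of the ovatodiolide skeleton | CCOP(=O)(OCC)[C@H]1C(=O)O[C@H]2/C=C(\C)C[C@@H]3C=C(CC/C=C(\C)CC[C@H]12)C(=O)O3
A3 | alternative 2 | seco iodoalkene aldehyde (C10 aldehyde, C11 2-iodoalkene) | C=C(I)CC[C@@H]1C(=C)C(=O)O[C@H]1/C=C(\C)C[C@@H]2C=C(CCC=O)C(=O)O2
A4 | alternative 2 | (1S,5R,10S,14R)-10-hydroxy macrocyclic bis-lactone (identical with 28) | C=C1C(=O)O[C@H]2/C=C(\C)C[C@@H]3C=C(CC[C@H](O)C(=C)CC[C@H]12)C(=O)O3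
A5 | alternative 3 | 15-membered macrolactone with C5 vinyl and C7 methylene | C=C[C@H]1C/C(C)=C/[C@@H]2OC(=O)C(=C)[C@H]2CC/C(C)=C/CCC(=C)C(=O)O1
A6 | alternative 3 | ovatodiolide | C=C1C(=O)O[C@H]2/C=C(\C)C[C@@H]3C=C(CC/C=C(\C)CC[C@H]12)C(=O)O3
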